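Target in chamigrene numbering (ring B = C1–C5 plus spiro C6; ring A = C6–C11, with C7 carrying =CH2, C10 carrying Br, C11 = CMe2): (2S,3R,6R,10R); on ring B, Br (C2) and Cl (C3) are cis and lie on the face of C7.
Cuts, in order: both C–Br bonds (to a C2,C10-diol, two SN2 inversions); the C10 carbinol to a ketone; ring A at C7–C8 and C9–C10, which releases C8–C9 as ethylene and leaves a 4-alkynal; C3–Cl/C2–O back to the C2=C3 alkene and a C10 acid; ring B at C1–C6 and C4–C5 (Diels–Alder) to isoprene and an α-methylene lactone.
Enabling feature: in ring A the sp2 carbon C7 and the functionalised C10 stand 1,4 across the adjacent quaternary carbons C6 and C11, so C7–C6–C11–C10 is a 4-alkynal whose tether carries no hydrogen; the aldehyde hydrogen becomes one hydrogen of the exocyclic methylene.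
Forward: ring B first (Diels–Alder, sets C6); the lactone is unpicked into ethynyl (C7) and acid (C10); a bridged chlorolactone (temporary ring) sets C3–Cl and C2–O; ring A is then closed by a rhodium-catalysed (4+2) annulation with ethylene, followed by ketone reduction and double bromination.
Stereochemistry: C6 from the catalyst-controlled Diels–Alder; C3 and C2 from the tether-enforced anti chlorolactonisation (C2 later inverted by bromide); C10 from reagent-controlled CBS reduction, then inverted by bromide.

Key step: step 8

Assumption: the (S)-oxazaborolidinium catalyst is taken to give the (5S)-adduct 4; the sense of induction with an α-methylene lactone is an extrapolation, and the (R)-catalyst is used if the opposite sense is found.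

Step 1
Reactants: 1 ketopantolactone (4,4-dimethyloxolane-2,3-dione)
Product: 2 4,4-dimethyl-3-methylideneoxolan-2-one
Conditions: Ph3PCH3Br, KOtBu, THF, 0 °C to rt
Reagents that add atoms: methyltriphenylphosphonium bromide, C[P+](c1ccccc1)(c1ccccc1)c1ccccc1.[Br-]
Why: Wittig methylenation should take place at the non-enolisable, strongly electrophilic ketone carbonyl rather than at the lactone carbonyl, giving the α-methylene lactone without forming a stereocentre.

Step 2
Reactants: 2 4,4-dimethyl-3-methylideneoxolan-2-one; 3 isoprene
Product: 4 (5S)-4,4,8-trimethyl-2-oxaspiro[4.5]dec-7-en-1-one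
Conditions: (S)-3,3-diphenyl-1-(o-tolyl)tetrahydro-1H,3H-pyrrolo[1,2-c][1,3,2]oxazaborole activated with HNTf2 (10 mol %), isoprene (5 equiv), CH2Cl2, −78 to −20 °C
Reagents that add atoms: none
Why: Catalytic enantioselective Diels–Alder reaction of an s-cis-locked acrylate-type dienophile, in which C1 of isoprene joins the lactone β-carbon so that the methyl group ends para to the new quaternary carbon and the boron-bound catalyst shields one face of the exocyclic alkene, which sets C6 as the only stereocentre.

Step 3
Reactants: 4 (5S)-4,4,8-trimethyl-2-oxaspiro[4.5]dec-7-en-1-one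
Product: 5 (5S)-4,4,8-trimethyl-2-oxaspiro[4.5]dec-7-en-1-ol (lactol, both anomers)
Conditions: (i-Bu)2AlH (1.1 equiv), CH2Cl2, −78 °C; Rochelle salt
Reagents that add atoms: none
Why: Partial lactone reduction with diisobutylaluminium hydride should stop at the aluminium hemiacetal at −78 °C, the anomeric centre being inconsequential and C6 untouched.

Step 4
Reactants: 5 (5S)-4,4,8-trimethyl-2-oxaspiro[4.5]dec-7-en-1-ol
Product: 7 2-[(1R)-1-ethynyl-4-methylcyclohex-3-en-1-yl]-2-methylpropan-1-ol, via hydroxy aldehyde 6 (not isolated)
Conditions: dimethyl (1-diazo-2-oxopropyl)phosphonate, K2CO3, MeOH, rt to 40 °C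
Reagents that add atoms: dimethyl (1-diazo-2-oxopropyl)phosphonate, CC(=O)C(=[N+]=[N-])P(=O)(OC)OC
Why: Ohira–Bestmann (Seyferth–Gilbert) homologation acts on the open hydroxy-aldehyde tautomer of the lactol, which has no α-hydrogen and so cannot epimerise or aldolise, and leaves C6 unchanged (its descriptor changes from S to R only through the priority rules).

Step 5
Reactants: 7 2-[(1R)-1-ethynyl-4-methylcyclohex-3-en-1-yl]-2-methylpropan-1-ol
Product: 9 2-[(1R)-1-ethynyl-4-methylcyclohex-3-en-1-yl]-2-methylpropanoic acid, via aldehyde 8 (not isolated)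
Conditions: 2,2,6,6-tetramethylpiperidin-1-oxyl (TEMPO, 20 mol %), PhI(OAc)2 (2.2 equiv), MeCN/H2O 1:1, rt
Reagents that add atoms: water, O
Why: Oxoammonium oxidation of the primary neopentyl alcohol through the aldehyde hydrate should give the acid without touching the alkyne or the trisubstituted alkene and without changing a stereocentre.

Step 6
Reactants: 9 2-[(1R)-1-ethynyl-4-methylcyclohex-3-en-1-yl]-2-methylpropanoic acid
Product: 10 (1R,5R,8R)-8-chloro-5-ethynyl-4,4,8-trimethyl-2-oxabicyclo[3.3.1]nonan-3-one
Conditions: 1,3-dichloro-5,5-dimethylhydantoin (0.6 equiv), DABCO (10 mol %), CHCl3, −20 °C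
Reagents that add atoms: 1,3-dichloro-5,5-dimethylhydantoin, CC1(C)N(Cl)C(=O)N(Cl)C1=O
Why: Chlorolactonisation (6-exo) in which the carboxylate on C11 can reach only C2 and only from the ring B face that carries C11 (ring B in the chair with C11 axial), while chlorine is delivered anti and axially to C3 on the face of the ethynyl group, so that C2–O and C3–Cl are set trans to each other and relative to C6 by the tether.

Step 7
Reactants: 10 (1R,5R,8R)-8-chloro-5-ethynyl-4,4,8-trimethyl-2-oxabicyclo[3.3.1]nonan-3-one
Product: 12 2-[(1R,3R,4R)-4-chloro-1-ethynyl-3-hydroxy-4-methylcyclohexyl]-2-methylpropanal, via bridged lactol 11 (not isolated)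
Conditions: (i-Bu)2AlH (1.1 equiv), CH2Cl2, −78 °C; Rochelle salt
Reagents that add atoms: none
Why: Partial lactone reduction with diisobutylaluminium hydride gives the lactol, which should open to the hydroxy aldehyde because ring B relaxes to the chair with C11 equatorial, where the C2 hydroxyl and C3 chloride are trans-diequatorial and cannot close to an epoxide, no stereocentre being affected.

Step 8
Reactants: 12 2-[(1R,3R,4R)-4-chloro-1-ethynyl-3-hydroxy-4-methylcyclohexyl]-2-methylpropanal; 13 ethylene
Product: 14 (6R,8R,9R)-9-chloro-8-hydroxy-1,1,9-trimethyl-5-methylidenespiro[5.5]undecan-2-one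
Conditions: [Rh(dppe)]2(BF4)2 (5 mol %; dppe = Ph2PCH2CH2PPh2), ethylene (10 bar), CH2Cl2, 40 °C
Reagents that add atoms: none
Why: Proposed new method: monovalent rhodium inserts into the aldehyde C–H bond of 12, the acyl rhodium hydride (trivalent rhodium) adds syn across the tethered terminal alkyne with hydride going to the terminal carbon, and the resulting five-membered acyl(alkenyl)rhodacycle (Rh–C10(=O)–C11–C6–C7(=CH2)) inserts ethylene and closes by C–C reductive elimination, so that C9–C10 and C7–C8 form in one catalytic cycle and the aldehyde hydrogen ends on the exocyclic methylene. The closest known reaction type is the rhodium-catalysed (4+2) annulation of 4-alkynals with alkynes or acrylamides, together with rhodium-catalysed hydroacylation of ethylene; what is new is ethylene as the two-carbon partner. Ring A closes as a formal (4+2) annulation, four carbons (C7, C6, C11, C10) coming from the rhodacycle and two from ethylene, the last bond arising by reductive elimination from a seven-membered rhodacycle. No stereocentre is created (C7 and C10 are sp2), and C6, C2 and C3 are remote from the metal and unchanged. The step needs hydride delivery to the alkyne terminus (secured by the five-membered chelate), ethylene insertion in preference to direct reductive elimination to a cyclopentenone or simple hydroacylation of ethylene (favoured by ethylene pressure, a non-coordinating solvent and the gem-dialkyl effect of the quaternary carbons C6 and C11), and a rhodacycle that cannot decompose (the tether has no α- or β-hydrogen, so neither enolisation nor β-hydride elimination is possible). The free hydroxyl and the tertiary chloride should be inert to the cationic rhodium catalyst.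

Step 9
Reactants: 14 (6R,8R,9R)-9-chloro-8-hydroxy-1,1,9-trimethyl-5-methylidenespiro[5.5]undecan-2-one
Product: 15 (2S,6R,8R,9R)-9-chloro-1,1,9-trimethyl-5-methylidenespiro[5.5]undecane-2,8-diol
Conditions: (R)-1-methyl-3,3-diphenyltetrahydro-1H,3H-pyrrolo[1,2-c][1,3,2]oxazaborole [(R)-Me-CBS, 20 mol %], catecholborane (3 equiv), toluene, −78 to −40 °C; MeOH, pH 7 buffer
Reagents that add atoms: none
Why: Corey–Bakshi–Shibata reduction under reagent control, in which the ketone is bound anti to its large quaternary flank (C11) and hydride is delivered to the face that gives the (S)-carbinol at C10 (spiro locant 2) independently of the remote ring B centres, catecholborane at low temperature leaving the exocyclic alkene alone.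

Step 10
Reactants: 15 (2S,6R,8R,9R)-9-chloro-1,1,9-trimethyl-5-methylidenespiro[5.5]undecane-2,8-diol
Product: 17 (2R,6R,8S,9R)-2,8-dibromo-9-chloro-1,1,9-trimethyl-5-methylidenespiro[5.5]undecane (target), via bromo alcohol 16 (not isolated)
Conditions: CBr4 (6 equiv), P(n-Oct)3 (6 equiv), 1-methylcyclohexene (10 equiv), toluene, 70 °C
Reagents that add atoms: carbon tetrabromide, BrC(Br)(Br)Br
Why: Double Appel bromination in which both alkoxyphosphonium ions (equatorial C2–O on ring B, expected to react first, and neopentylic C10–O on ring A) are displaced by bromide with SN2 inversion, turning the C2 hydroxyl into the bromide cis to the C3 chloride and the (10S)-alcohol into the (10R)-bromide, while the alkene scavenger removes HBr so that the methylidene group and the tertiary chloride survive.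

Compound list
1 | ketopantolactone (4,4-dimethyloxolane-2,3-dione) | CC1(C)COC(=O)C1=O | starting material
2 | 4,4-dimethyl-3-methylideneoxolan-2-one | C=C1C(=O)OCC1(C)C | intermediate
3 | isoprene (2-methylbuta-1,3-diene) | C=CC(C)=C | starting material
4 | (5S)-4,4,8-trimethyl-2-oxaspiro[4.5]dec-7-en-1-one | O=C1OCC(C)(C)[C@@]12CCC(C)=CC2 | intermediate
5 | (5S)-4,4,8-trimethyl-2-oxaspiro[4.5]dec-7-en-1-ol (lactol, both anomers) | OC1OCC(C)(C)[C@@]12CCC(C)=CC2 | intermediate
6 | (1S)-1-(1-hydroxy-2-methylpropan-2-yl)-4-methylcyclohex-3-ene-1-carbaldehyde (open form of 5) | OCC(C)(C)[C@]1(C=O)CCC(C)=CC1 | intermediate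
7 | 2-[(1R)-1-ethynyl-4-methylcyclohex-3-en-1-yl]-2-methylpropan-1-ol | OCC(C)(C)[C@]1(C#C)CCC(C)=CC1 | intermediate
8 | 2-[(1R)-1-ethynyl-4-methylcyclohex-3-en-1-yl]-2-methylpropanal | O=CC(C)(C)[C@]1(C#C)CCC(C)=CC1 | intermediate
9 | 2-[(1R)-1-ethynyl-4-methylcyclohex-3-en-1-yl]-2-methylpropanoic acid | OC(=O)C(C)(C)[C@]1(C#C)CCC(C)=CC1 | intermediate
10 | (1R,5R,8R)-8-chloro-5-ethynyl-4,4,8-trimethyl-2-oxabicyclo[3.3.1]nonan-3-one | CC1(C)C(=O)O[C@@H]2C[C@@]1(C#C)CC[C@@]2(C)Cl | intermediate
11 | (1R,5R,8R)-8-chloro-5-ethynyl-4,4,8-trimethyl-2-oxabicyclo[3.3.1]nonan-3-ol (bridged lactol, both anomers) | CC1(C)C(O)O[C@@H]2C[C@@]1(C#C)CC[C@@]2(C)Cl | intermediate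
12 | 2-[(1R,3R,4R)-4-chloro-1-ethynyl-3-hydroxy-4-methylcyclohexyl]-2-methylpropanal | O=CC(C)(C)[C@]1(C#C)CC[C@@](C)(Cl)[C@H](O)C1 | intermediate
13 | ethylene | C=C | starting material
14 | (6R,8R,9R)-9-chloro-8-hydroxy-1,1,9-trimethyl-5-methylidenespiro[5.5]undecan-2-one | C=C1CCC(=O)C(C)(C)[C@@]12CC[C@@](C)(Cl)[C@H](O)C2 | intermediate
15 | (2S,6R,8R,9R)-9-chloro-1,1,9-trimethyl-5-methylidenespiro[5.5]undecane-2,8-diol | C=C1CC[C@H](O)C(C)(C)[C@@]12CC[C@@](C)(Cl)[C@H](O)C2 | intermediate
16 | (2S,6R,8S,9R)-8-bromo-9-chloro-1,1,9-trimethyl-5-methylidenespiro[5.5]undecan-2-ol | C=C1CC[C@H](O)C(C)(C)[C@@]12CC[C@@](C)(Cl)[C@@H](Br)C2 | intermediate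
17 | (2R,6R,8S,9R)-2,8-dibromo-9-chloro-1,1,9-trimethyl-5-methylidenespiro[5.5]undecane | C=C1CC[C@@H](Br)C(C)(C)[C@@]12CC[C@@](C)(Cl)[C@@H](Br)C2 | target

Total step count: 10. Longest linear sequence: 10 steps (1 to 17).

Steps most likely to fail

Step 8 (Proposed new method). The acyl rhodium hydride may be diverted before ethylene inserts: direct reductive elimination of the rhodacycle to a cyclopentenone, simple hydroacylation of ethylene without ring closure, or oligomerisation of the terminal alkyne. The fallback forms the two bonds one after the other by known chemistry. It sets out from 12: addition of vinylmagnesium bromide (excess, THF, −78 °C) gives the allylic alcohol 4-[(1R,3R,4R)-4-chloro-1-ethynyl-3-hydroxy-4-methylcyclohexyl]-4-methylpent-1-en-3-ol F1 (C9–C10 bond). MnO2 in CH2Cl2 should oxidise only the allylic carbinol to the vinyl ketone F2. Bu3SnH/AIBN (benzene, 80 °C, slow addition) adds a stannyl radical to the alkyne terminus, and the vinyl radical at C7 closes 6-endo onto the enone β-carbon (C7–C8 bond) to give the exocyclic vinylstannane F3. Protodestannylation (HCl, 1 equiv, CH2Cl2, −20 °C) returns to the route at 14.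

Step 10. Displacement at C2 must bring bromide in axially, syn to the axial ring A carbon C7. It may stall, or be overtaken by participation of the C3 chloride (retention or halide migration), while the neopentylic C10 centre may rearrange. The fallback moves the C2 displacement to a stage where the syn-axial group is only the slender ethynyl group and separates the two inversions. It sets out from 10: aminolysis with MeNH(OMe)·HCl/AlMe3 (CH2Cl2) opens the lactone to the hydroxy Weinreb amide F4. Appel bromination (CBr4, P(n-Oct)3, toluene) inverts C2 to give the bromo Weinreb amide F5. (i-Bu)2AlH (−78 °C) gives the bromo aldehyde F6. Ring A is closed as in step 8 (or by its fallback) to the bromo ketone F7. CBS reduction as in step 9 then gives 16, where the fallback comes back to the route; a single Appel displacement at C10 under the step 10 conditions gives 17.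

Step 6. Lactonisation needs ring B in its less favourable chair (C11 axial), so the chloriranium ion may be lost by proton loss to an allylic chloride or by intermolecular capture before the carboxylate closes. The fallback separates C–O from C–Cl formation. It sets out from 9: iodolactonisation (I2, NaHCO3, MeCN/H2O), the most reliable halolactonisation and under the same tether control, gives the iodolactone F8. DBU (toluene, 80 °C) removes HI anti-periplanar through the axial hydrogen at C4 to give the alkene lactone F9. Anhydrous HCl (CH2Cl2, −40 °C) adds in the Markovnikov sense, with axial capture of the tertiary C3 cation anti to the C2–O bond on the locked bicycle, and returns to the route at 10.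

Further compounds
F1 | step 8 | 4-[(1R,3R,4R)-4-chloro-1-ethynyl-3-hydroxy-4-methylcyclohexyl]-4-methylpent-1-en-3-ol (both carbinol epimers) | C=CC(O)C(C)(C)[C@]1(C#C)CC[C@@](C)(Cl)[C@H](O)C1
F2 | step 8 | 4-[(1R,3R,4R)-4-chloro-1-ethynyl-3-hydroxy-4-methylcyclohexyl]-4-methylpent-1-en-3-one | C=CC(=O)C(C)(C)[C@]1(C#C)CC[C@@](C)(Cl)[C@H](O)C1
F3 | step 8 | 5-[(tributylstannyl)methylidene] analogue of 14 (ring stereocentres as in 14, alkene geometry open) | CCCC[Sn](CCCC)(CCCC)C=C1CCC(=O)C(C)(C)[C@@]12CC[C@@](C)(Cl)[C@H](O)C2
F4 | step 10 | 2-[(1R,3R,4R)-4-chloro-1-ethynyl-3-hydroxy-4-methylcyclohexyl]-N-methoxy-N,2-dimethylpropanamide | CON(C)C(=O)C(C)(C)[C@]1(C#C)CC[C@@](C)(Cl)[C@H](O)C1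
F5 | step 10 | 2-[(1R,3S,4R)-3-bromo-4-chloro-1-ethynyl-4-methylcyclohexyl]-N-methoxy-N,2-dimethylpropanamide | CON(C)C(=O)C(C)(C)[C@]1(C#C)CC[C@@](C)(Cl)[C@@H](Br)C1
F6 | step 10 | 2-[(1R,3S,4R)-3-bromo-4-chloro-1-ethynyl-4-methylcyclohexyl]-2-methylpropanal | O=CC(C)(C)[C@]1(C#C)CC[C@@](C)(Cl)[C@@H](Br)C1
F7 | step 10 | (6R,8S,9R)-8-bromo-9-chloro-1,1,9-trimethyl-5-methylidenespiro[5.5]undecan-2-one | C=C1CCC(=O)C(C)(C)[C@@]12CC[C@@](C)(Cl)[C@@H](Br)C2
F8 | step 6 | (1R,5R,8R)-5-ethynyl-8-iodo-4,4,8-trimethyl-2-oxabicyclo[3.3.1]nonan-3-one | CC1(C)C(=O)O[C@@H]2C[C@@]1(C#C)CC[C@@]2(C)I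
F9 | step 6 | (1R,5R)-5-ethynyl-4,4,8-trimethyl-2-oxabicyclo[3.3.1]non-7-en-3-one | CC1(C)C(=O)O[C@@H]2C[C@@]1(C#C)CC=C2C
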